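**Retrosynthetic overview**
- Ring B (2H-pyran): retro-oxa-6π opens it to a 1-oxatriene. Retro-Knoevenagel then gives prenal and 2-benzoyl-4,4-diprenylcyclohexane-1,3,5-trione.
- Ring A (carbocycle) is not taken from an arene. A retro double Claisen ([3+3]) gives the benzoylacetone 1,3-dianion, which brings the benzoyl group, and dimethyl diprenylmalonate, which brings the quaternary carbon.
- Diprenylmalonate comes from double alkylation of dimethyl malonate with prenyl bromide.
- Ring order: ring A closes first, then ring B, both in one flask from acyclic material. The phenyl ring is bought.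

Assumption: the SMILES has no stereocentre (C-8 carries two identical prenyl groups) and no configurable double bond, so the target is achiral and needs no enantiocontrol.

**Step 1**
Reactants: 1 dimethyl malonate; 2 prenyl bromide (1-bromo-3-methylbut-2-ene, 2.4 equiv)
Product: 4 dimethyl 2,2-bis(3-methylbut-2-en-1-yl)malonate, via monoprenyl malonate 3 (not isolated)
Conditions: NaH (2.5 equiv), THF/DMF 4:1, 0 °C → rt
Reagents that add atoms: none
Why: Double malonic ester alkylation (SN2), in which the soft enolate attacks the primary allylic terminus without SN2′, excess NaH and 2 drive 3 on to 4, and the new quaternary carbon bears two identical groups so it is not a stereocentre.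

**Step 2**
Reactants: 4 dimethyl 2,2-bis(3-methylbut-2-en-1-yl)malonate; 5 benzoylacetone (1-phenylbutane-1,3-dione); 6 prenal (3-methylbut-2-enal)
Product: 11 6-benzoyl-7-hydroxy-2,2-dimethyl-8,8-bis(3-methylbut-2-en-1-yl)-2H-chromen-5(8H)-one (target), via dilithio dianion 7 (not isolated), via triketo ester 8 (not isolated), via benzoyl trione 9 (not isolated), via oxatriene 10 (not isolated)
Conditions: 5, LiN(i-Pr)2 (3.2 equiv), THF, −78 → 0 °C; 4, 0 °C → rt; MeOH, 65 °C; AcOH (6 equiv), ethylenediammonium diacetate (20 mol %), 6 (1.5 equiv), 60 °C (one flask)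
Reagents that add atoms: none
Why: Proposed new method: the terminal carbanion of 7 is acylated by one ester of non-enolisable 4 (β-diketone dianion γ-acylation); triketo ester 8 cannot aldolise because its C-2 is quaternary and cannot rest as its enol lactone under equilibrating LiOMe/MeOH, so its C-6 closes on the second ester (Claisen/Dieckmann cyclisation, favoured by the gem-dialkyl effect and the very acidic β-triketone 9); after buffering, the only free ring CH2 of 9 undergoes Knoevenagel condensation with 6 to give 10, whose reversible oxa-6π electrocyclisation should use the C-5 ketone next to the quaternary carbon, the only carbonyl that is neither enolised nor chelated, and so keeps the hydrogen-bonded benzoyl enol intact; the closest known reaction types are the biomimetic Claisen cyclisation of 3,5,7-triketo esters to acylphloroglucinols and the amine-salt-catalysed formal [3+3] of cyclic 1,3-diones with enals; no stereocentre is formed.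

**Compound list**
1 | dimethyl malonate | COC(=O)CC(=O)OC | starting material
2 | prenyl bromide (1-bromo-3-methylbut-2-ene) | CC(C)=CCBr | starting material
3 | dimethyl 2-(3-methylbut-2-en-1-yl)malonate (not isolated) | COC(=O)C(CC=C(C)C)C(=O)OC | intermediate
4 | dimethyl 2,2-bis(3-methylbut-2-en-1-yl)malonate | COC(=O)C(CC=C(C)C)(CC=C(C)C)C(=O)OC | intermediate
5 | benzoylacetone (1-phenylbutane-1,3-dione) | CC(=O)CC(=O)c1ccccc1 | starting material
6 | prenal (3-methylbut-2-enal) | CC(C)=CC=O | starting material
7 | dilithium 1,3-dianion of benzoylacetone (not isolated) | [Li+].[Li+].[CH2-]C(=O)[CH-]C(=O)c1ccccc1 | intermediate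
8 | methyl 2,2-bis(3-methylbut-2-en-1-yl)-3,5,7-trioxo-7-phenylheptanoate (present as lithium enolate, not isolated) | COC(=O)C(CC=C(C)C)(CC=C(C)C)C(=O)CC(=O)CC(=O)c1ccccc1 | intermediate
9 | 2-benzoyl-3-hydroxy-4,4-bis(3-methylbut-2-en-1-yl)cyclohex-2-ene-1,5-dione, the enol of the 1,3,5-trione (not isolated) | O=C1CC(=O)C(CC=C(C)C)(CC=C(C)C)C(O)=C1C(=O)c1ccccc1 | intermediate
10 | 2-benzoyl-3-hydroxy-6-(3-methylbut-2-en-1-ylidene)-4,4-bis(3-methylbut-2-en-1-yl)cyclohex-2-ene-1,5-dione, reactive isomer with the dienyl chain syn to the C-5 carbonyl (not isolated) | CC(C)=C/C=C1/C(=O)C(C(=O)c2ccccc2)=C(O)C(CC=C(C)C)(CC=C(C)C)C1=O | intermediate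
11 | 6-benzoyl-7-hydroxy-2,2-dimethyl-8,8-bis(3-methylbut-2-en-1-yl)-2H-chromen-5(8H)-one (achiral) | CC(C)=CCC1(CC=C(C)C)C(O)=C(C(=O)c2ccccc2)C(=O)C2=C1OC(C)(C)C=C2 | target

**Total step count:** 2. **Longest linear sequence:** 2.

**Steps most likely to fail.** The route has only two steps, so step 2 is listed once for each of its two independent ring closures.

First, step 2, closure of ring A. The α-quaternary esters of 4 may react too slowly with 7. The sequence may also stall at 8 or at its six-membered enol lactone. The fallback sets out from 4 and comes back at 8. It desymmetrises the malonate so that two different acyl donors make the two C–C bonds. KOH (1 equiv) in MeOH gives monomethyl 2,2-diprenylmalonate F1. 1,1'-Carbonyldiimidazole in THF converts this to the acyl imidazole of the half ester F2. F2 acylates 7 at −78 °C at the imidazolide carbonyl only. Compound 8 is then isolated and taken through the rest of step 2, using NaOMe or Mg(OMe)2 in MeOH for the Claisen closure before 6 is added. Both rings therefore still close in one flask.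

Second, step 2, closure of ring B. Oxatriene 10 could close on the C-1 carbonyl, which would put the pyran oxygen next to the benzoyl-bearing carbon. It could also be trapped by a second molecule of 9. The fallback sets out from 2 and comes back at 11. It fixes the pyran oxygen on an arene first and dearomatises last. Purchased 2,4,6-trihydroxybenzophenone F3 is O-alkylated at its only non-chelated 4-OH with 3-chloro-3-methylbut-1-yne (K2CO3, KI, acetone). This gives (2,6-dihydroxy-4-[(2-methylbut-3-yn-2-yl)oxy]phenyl)(phenyl)methanone F4. Heating F4 in xylene at 140 °C triggers propargyl Claisen rearrangement, 1,5-H shift and oxa-6π closure. Both ortho positions are equivalent, so (5,7-dihydroxy-2,2-dimethyl-2H-chromen-6-yl)(phenyl)methanone F5 is the only possible regioisomer. Two successive C-8 alkylations with 2 (KOH, H2O, 0 °C) follow, the second being an alkylative dearomatisation, and give 11.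

Third, step 1. The second alkylation may be incomplete, O-alkylation may compete, or 2 may be lost by elimination. The fallback sets out from 1 and comes back at 4. It replaces SN2 chemistry by a double Tsuji–Trost allylation using purchased prenyl acetate, NaH and Pd(PPh3)4 (zerovalent palladium) in THF at 60 °C. The soft malonate attacks the less substituted terminus of the π-allyl complex to give the linear prenyl groups. No new isolated compound is made.

**Further compounds**
F1 | step 2 | 2-(methoxycarbonyl)-5-methyl-2-(3-methylbut-2-en-1-yl)hex-4-enoic acid (monomethyl 2,2-diprenylmalonate) | COC(=O)C(CC=C(C)C)(CC=C(C)C)C(=O)O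
F2 | step 2 | methyl 2-(1H-imidazole-1-carbonyl)-5-methyl-2-(3-methylbut-2-en-1-yl)hex-4-enoate | COC(=O)C(CC=C(C)C)(CC=C(C)C)C(=O)n1ccnc1
F3 | step 2 | 2,4,6-trihydroxybenzophenone (purchased) | O=C(c1ccccc1)c1c(O)cc(O)cc1O
F4 | step 2 | (2,6-dihydroxy-4-[(2-methylbut-3-yn-2-yl)oxy]phenyl)(phenyl)methanone | C#CC(C)(C)Oc1cc(O)c(C(=O)c2ccccc2)c(O)c1
F5 | step 2 | (5,7-dihydroxy-2,2-dimethyl-2H-chromen-6-yl)(phenyl)methanone | CC1(C)C=Cc2c(O1)cc(O)c(C(=O)c1ccccc1)c2O
F0 | step 1 | none | none
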